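**Retrosynthetic overview**
1. Target 14 ⇒ 12: photochemical oxidative radical 6-endo spirocyclisation with O2 capture forms C-6–C-8' and C-7'–OH and closes the six-membered carbocycle last.
2. 12 ⇒ 6 + 10: reductive Knoevenagel alkylation forms C-6–C-1'.
3. 6 ⇒ phloroglucinol 1: Friedel–Crafts acylation, then dearomative gem-diprenylation (ring A is the purchased aromatic ring).
4. 10 ⇒ (S)-limonene 7: ozonolysis, then intramolecular aldol addition (cyclopentane formed first; C-6' is bought, C-2' and C-3' are relayed from it).
5. Ring order: ring A (bought, dearomatised) and cyclopentane (aldol) → joined → spiro cyclohexane (photochemical step, sets C-6 and C-7').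

Assumption: the target is drawn as one enol tautomer of the 2-acyl-1,3-dione; all keto–enol tautomers of ring A are treated as one compound.
Locants: ring A is C-1 (C=O between spiro and acyl-bearing carbon), C-2 (acyl-bearing), C-3 (enol C–OH), C-4 (C(prenyl)2), C-5 (C=O), C-6 (spiro). Terpenoid carbons are C-1' (CH2 on C-6), C-2' and C-6' (ring-fusion CH), C-3' (C(CH3)OH in the five-membered ring), C-4', C-5', C-7' (C(CH3)OH in the six-membered ring), C-8' (CH2 on C-6).

**Route**

Step 1
Reactants: 1 phloroglucinol; 2 isovaleryl chloride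
Product: 3 phlorisovalerophenone [1-(2,4,6-trihydroxyphenyl)-3-methylbutan-1-one]
Conditions: AlCl3 (4 equiv), PhNO2/CH2Cl2, 0 °C to rt; aq HCl
Reagents that add atoms: none
Why: Friedel–Crafts C-acylation of the very nucleophilic phloroglucinol stops at the mono-ketone because the chelated aryl ketone is deactivated, and no stereocentre is formed.

Step 2
Reactants: 3 phlorisovalerophenone; 4 prenyl bromide (2.1 equiv)
Product: 6 3,5-dihydroxy-2-(3-methylbutanoyl)-4,4-bis(3-methylbut-2-en-1-yl)cyclohexa-2,5-dien-1-one, via 3-prenylphlorisovalerophenone 5 (not isolated)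
Conditions: NaOMe (2.2 equiv), MeOH, 0 °C to rt; aq HCl; chromatography
Reagents that add atoms: none
Why: Base-mediated dearomative C-alkylation of the phloroglucinate (lupulone-type gem-diprenylation), in which the second prenyl bromide attacks the already prenylated, more electron-rich carbon of 5 in competition with the free ring carbon, so 6 is separated from the aromatic 3,5-diprenyl isomer; no stereocentre is formed.

Step 3
Reactants: 7 (S)-(−)-limonene
Product: 9 (3S)-6-oxo-3-(prop-1-en-2-yl)heptanal, via limonene ring ozonide 8 (not isolated)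
Conditions: O3 (1.0 equiv, Sudan red 7B end-point), CH2Cl2, −78 °C; then Me2S, −78 °C to rt
Reagents that add atoms: ozone, [O-][O+]=O
Why: Ozonolysis with reductive work-up cleaves the electron-rich trisubstituted ring alkene well before the 1,1-disubstituted isopropenyl group when ozone is limited to one equivalent, and the limonene stereocentre (future C-6') is untouched.

Step 4
Reactants: 9 (3S)-6-oxo-3-(prop-1-en-2-yl)heptanal
Product: 10 (1R,2S,5S)-2-hydroxy-2-methyl-5-(prop-1-en-2-yl)cyclopentane-1-carbaldehyde
Conditions: pyrrolidine (20 mol %), AcOH (20 mol %), THF, 0 °C, 12 h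
Reagents that add atoms: none
Why: Enamine-mediated intramolecular aldol addition of the aldehyde α-carbon onto the methyl ketone, stopped before dehydration at 0 °C without water removal; because aldol/retro-aldol and C-2' epimerisation are reversible, the thermodynamic diastereomer accumulates with CHO trans to both the C-3' methyl and the C-6' isopropenyl group and cis (hydrogen-bonded) to the new tertiary OH, so C-2' and C-3' are set by the limonene-derived C-6'.

Step 5
Reactants: 6 3,5-dihydroxy-2-(3-methylbutanoyl)-4,4-bis(3-methylbut-2-en-1-yl)cyclohexa-2,5-dien-1-one; 10 (1R,2S,5S)-2-hydroxy-2-methyl-5-(prop-1-en-2-yl)cyclopentane-1-carbaldehyde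
Product: 12 3,5-dihydroxy-6-{[(1R,2S,5S)-2-hydroxy-2-methyl-5-(prop-1-en-2-yl)cyclopentyl]methyl}-2-(3-methylbutanoyl)-4,4-bis(3-methylbut-2-en-1-yl)cyclohexa-2,5-dien-1-one, via alkylidene trione 11 (not isolated)
Conditions: Hantzsch ester (1.2 equiv), ethylenediammonium diacetate (10 mol %), CH2Cl2/EtOH, rt
Reagents that add atoms: none
Why: Three-component reductive Knoevenagel alkylation, in which the only C–H acidic ring carbon of 6 condenses with the aldehyde and the alkylidene-1,3-dione 11 is reduced at once by conjugate hydride transfer from the Hantzsch ester; this excludes O-alkylation, leaves the prenyl and isopropenyl alkenes and the tertiary alcohol untouched, and C-2' keeps its thermodynamic configuration.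

Step 6
Reactants: 12 3,5-dihydroxy-6-{[(1R,2S,5S)-2-hydroxy-2-methyl-5-(prop-1-en-2-yl)cyclopentyl]methyl}-2-(3-methylbutanoyl)-4,4-bis(3-methylbut-2-en-1-yl)cyclohexa-2,5-dien-1-one
Product: 14 CNP0198642.1 (target spiro-triketone), via tertiary hydroperoxide 13 (not isolated)
Conditions: Fe(OTf)3 (10 mol %), NaOAc (0.5 equiv), air (1 atm), MeCN, 427 nm LEDs, 0 °C; then PPh3 (1.5 equiv), 0 °C to rt
Reagents that add atoms: dioxygen, O=O
Why: Proposed new method: the trivalent-iron chelate of the enolised 2-acyl-1,3-dione of 12 (the coloured species of the FeCl3 enol test) is excited into its ligand-to-metal charge-transfer band and releases divalent iron plus the ring A radical, whose C-6 (α,α'-dicarbonyl) position closes 6-endo-trig on the CH2 terminus of the isopropenyl group through a chair with both cyclopentane bonds equatorial (trans-hydrindane), placing the unchelated, conformationally free C-5 carbonyl next to the sp3 C(prenyl)2 carbon in the crowded axial site and the rigid hydrogen-bonded C-1/C-2/C-3 enol-triketone half equatorial (sets C-6), after which O2 adds to the planar tertiary C-7' radical from the equatorial face opposite that axial carbonyl (sets C-7' with OH equatorial and CH3 axial), divalent iron reduces the peroxyl radical to hydroperoxide 13 and regenerates trivalent iron, and PPh3 deoxygenates 13 to 14; the closest known reaction types are the Mn(OAc)3-mediated oxidative free-radical 6-endo cyclisation of 2-alkenyl-1,3-dicarbonyls with aerobic trapping and FeCl3 ligand-to-metal charge-transfer photocatalysis, neither of which has been shown for an iron enolate of a dearomatised acylphloroglucinol.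

**Compound list**
1 | phloroglucinol (benzene-1,3,5-triol) | Oc1cc(O)cc(O)c1 | starting material
2 | isovaleryl chloride (3-methylbutanoyl chloride) | CC(C)CC(Cl)=O | starting material
3 | phlorisovalerophenone, 1-(2,4,6-trihydroxyphenyl)-3-methylbutan-1-one | CC(C)CC(=O)c1c(O)cc(O)cc1O | intermediate
4 | prenyl bromide (1-bromo-3-methylbut-2-ene) | CC(C)=CCBr | starting material
5 | 3-prenylphlorisovalerophenone (not isolated) | CC(C)CC(=O)c1c(O)cc(O)c(CC=C(C)C)c1O | intermediate
6 | 3,5-dihydroxy-2-(3-methylbutanoyl)-4,4-bis(3-methylbut-2-en-1-yl)cyclohexa-2,5-dien-1-one (dearomatised gem-diprenyl acylphloroglucinol) | CC(C)CC(=O)C1=C(O)C(CC=C(C)C)(CC=C(C)C)C(O)=CC1=O | intermediate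
7 | (S)-(−)-limonene | CC1=CC[C@H](CC1)C(C)=C | starting material
8 | secondary ozonide (1,2,4-trioxolane) of the ring alkene of 7, mixture at the two acetal carbons, isopropenyl stereocentre as in 7 (not isolated) | CC12CC[C@@H](CC(O1)OO2)C(C)=C | intermediate
9 | (3S)-6-oxo-3-(prop-1-en-2-yl)heptanal | CC(=O)CC[C@@H](CC=O)C(C)=C | intermediate
10 | (1R,2S,5S)-2-hydroxy-2-methyl-5-(prop-1-en-2-yl)cyclopentane-1-carbaldehyde (CHO cis to OH, trans to CH3 and to isopropenyl) | O=C[C@@H]1[C@H](CC[C@]1(C)O)C(C)=C | intermediate
11 | 3-hydroxy-6-{[(1R,2S,5S)-2-hydroxy-2-methyl-5-(prop-1-en-2-yl)cyclopentyl]methylidene}-2-(3-methylbutanoyl)-4,4-bis(3-methylbut-2-en-1-yl)cyclohex-2-ene-1,5-dione, E/Z mixture (not isolated) | CC(C)=CCC1(CC=C(C)C)C(=O)C(=C[C@@H]2[C@H](CC[C@]2(C)O)C(C)=C)C(=O)C(C(=O)CC(C)C)=C1O | intermediate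
12 | 3,5-dihydroxy-6-{[(1R,2S,5S)-2-hydroxy-2-methyl-5-(prop-1-en-2-yl)cyclopentyl]methyl}-2-(3-methylbutanoyl)-4,4-bis(3-methylbut-2-en-1-yl)cyclohexa-2,5-dien-1-one | CC(C)=CCC1(CC=C(C)C)C(O)=C(C[C@@H]2[C@H](CC[C@]2(C)O)C(C)=C)C(=O)C(C(=O)CC(C)C)=C1O | intermediate
13 | C-7' hydroperoxide of the target: OOH in place of the C-7' OH, all stereocentres as in 14 (not isolated) | CC(C)=CCC1(CC=C(C)C)C(=O)[C@@]2(C[C@@H]3[C@H](CC[C@]3(C)O)[C@@](C)(OO)C2)C(=O)C(C(=O)CC(C)C)=C1O | intermediate
14 | CNP0198642.1: ring A (3-hydroxy-2-(3-methylbutanoyl)-4,4-diprenylcyclohex-2-ene-1,5-dione) spiro-fused at C-6 to a trans-hydrindane; C-6 S, C-2' R, C-3' S, C-6' S, C-7' S; both OH groups on the face of H-6', both CH3 groups and the C-5 carbonyl on the face of H-2' | CC(C)=CCC1(CC=C(C)C)C(=O)[C@@]2(C[C@@H]3[C@H](CC[C@]3(C)O)[C@@](C)(O)C2)C(=O)C(C(=O)CC(C)C)=C1O | target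

**Step count and risks**
Total steps: 6. Longest linear sequence: 4 steps (7 → 9 → 10 → 12 → 14; the ring A branch 1 → 3 → 6 → 12 → 14 is equally long).

Most likely to fail, first: step 6, the new photochemical step. The charge-transfer homolysis of the iron enolate may be inefficient. The C-6 radical may instead close 5-exo onto a prenyl group at C-4 or be oxygenated directly at C-6. The axial/equatorial preference that sets C-6 rests on a conformational argument, not on precedent. The fallback uses known chemistry, sets out from 12 and comes back at 14. Compound 12 is treated with Mn(OAc)3·2H2O (2.2 equiv) and Cu(OAc)2·H2O (1 equiv) in degassed AcOH at rt. This is the thermal oxidative free-radical cyclisation: trivalent manganese generates the same C-6 radical, which closes 6-endo, and divalent copper oxidises the cyclised tertiary radical to the less substituted alkene, giving the 7'-methylidene spirocycle F1. A Mukaiyama hydration of F1 (Co(acac)2 20 mol %, PhSiH3, O2, THF, 0 °C, then PPh3) then adds H to the exocyclic CH2 and O2 to the same tertiary C-7' radical from the equatorial face, passing through hydroperoxide 13 to 14. The 1,1-disubstituted alkene reacts faster than the trisubstituted prenyl groups, so the hydration is stopped at partial conversion.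

Second: step 2, the regiochemistry of the second prenylation. Attack at the free ring carbon gives the aromatic 3,5-diprenyl isomer, and 6 may be the minor product. The fallback changes the order of bond formation, sets out from 3 and 10 and comes back at 12. Excess 3 (3 equiv) and 10 are combined under the conditions of step 5 (Hantzsch ester, ethylenediammonium diacetate, CH2Cl2/MeOH). Condensation gives the ortho-quinone methide F2, which is reduced in situ to the C-alkylated aromatic 3-{[(1R,2S,5S)-2-hydroxy-2-methyl-5-(prop-1-en-2-yl)cyclopentyl]methyl}phlorisovalerophenone F3. Treatment of F3 with prenyl bromide 4 (2.2 equiv) and NaOMe in MeOH at 0 °C puts the first prenyl group on the only free ring carbon to give the 5-prenyl derivative F4. The second prenyl group then goes to the same carbon (lupulone-type dearomatisation) in preference to the carbon bearing the bulky cyclopentylmethyl group, giving 12.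

Third: step 4, where the aldol may run on to the enal or give the wrong C-3' epimer under kinetic control. The fallback sets out from 9 and comes back at 10. Aldol condensation (piperidine/AcOH, toluene, reflux with water removal) gives (5R)-2-methyl-5-(prop-1-en-2-yl)cyclopent-1-ene-1-carbaldehyde F5. Weitz–Scheffer epoxidation (H2O2, NaOH, MeOH, 0 °C) anti to the isopropenyl group gives the epoxy aldehyde (1R,2R,5S)-5-methyl-2-(prop-1-en-2-yl)-6-oxabicyclo[3.1.0]hexane-1-carbaldehyde F6. Reductive opening of the α,β-epoxy carbonyl at the α-carbon with PhSeNa (from PhSeSePh and NaBH4, EtOH, AcOH, 0 °C) then gives 10, with C-2' settling trans to both neighbours on protonation.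

**Further compounds**
F1 | step 6 | 7'-methylidene spirocycle: 14 with C-7' carrying an exocyclic CH2 in place of CH3 and OH, other stereocentres as in 14 | CC(C)=CCC1(CC=C(C)C)C(=O)[C@@]2(C[C@@H]3[C@H](CC[C@]3(C)O)C(=C)C2)C(=O)C(C(=O)CC(C)C)=C1O
F2 | step 2 | ortho-quinone methide from 3 and 10, E/Z mixture (not isolated) | CC(C)CC(=O)C1=C(O)C=C(O)C(=C[C@@H]2[C@H](CC[C@]2(C)O)C(C)=C)C1=O
F3 | step 2 | 1-(2,4,6-trihydroxy-3-{[(1R,2S,5S)-2-hydroxy-2-methyl-5-(prop-1-en-2-yl)cyclopentyl]methyl}phenyl)-3-methylbutan-1-one | CC(C)CC(=O)c1c(O)cc(O)c(C[C@@H]2[C@H](CC[C@]2(C)O)C(C)=C)c1O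
F4 | step 2 | 5-prenyl derivative of F3 (not isolated) | CC(C)CC(=O)c1c(O)c(CC=C(C)C)c(O)c(C[C@@H]2[C@H](CC[C@]2(C)O)C(C)=C)c1O
F5 | step 4 | (5R)-2-methyl-5-(prop-1-en-2-yl)cyclopent-1-ene-1-carbaldehyde | O=CC1=C(C)CC[C@@H]1C(C)=C
F6 | step 4 | (1R,2R,5S)-5-methyl-2-(prop-1-en-2-yl)-6-oxabicyclo[3.1.0]hexane-1-carbaldehyde (oxirane oxygen anti to isopropenyl) | O=C[C@]12O[C@@]1(C)CC[C@@H]2C(C)=C
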